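**Plan**

- Retrosynthesis: the free OH of ring B is unmasked last by cleaving one O–CH3 bond of the symmetric bis(methyl ether). Before that, the four C–Br bonds and two temporary C5–N bonds are traced back to a bis(4-methoxyaniline).
- Key cut: in each ring the oxygen at C2 (OMe on ring A, OH on ring B; C1 carries the diaryl ether oxygen) lies para to the unsubstituted C5. Both C2–O bonds are therefore cut together, leading back to a bis(N-arylhydroxylamine) with nitrogen at C5 and to methanol.
- Forward order: no ring is formed and the diaryl ether is bought intact. The sequence is NH2 to NO2 to NHOH, twofold para-methoxylation through nitrenium ions, tetrabromination ortho to the amines, twofold deamination, and mono-demethylation.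
- Stereochemistry: the target is achiral. Only regiochemistry is at stake, set by para capture of the nitrenium ions and by ortho direction from the C5 amino groups.

Key step: step 3

Remark on the chemistry: both rings are numbered C1 (ether oxygen), C2 (OMe or OH), C4 and C6 (Br), C5 (H in the target, N in the intermediates). The bis-hydroxylamine 3 is assumed stable enough to be isolated and used at once.

**Route**

Step 1
Reactants: 1 3,3'-oxydianiline
Product: 2 1,1'-oxybis(3-nitrobenzene)
Conditions: NaBO3·4H2O (10 equiv), AcOH, 55 °C, slow addition of 1
Reagents that add atoms: sodium perborate tetrahydrate, [Na+].[O-]B1OO1.O.O.O.O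
Why: Oxidation of anilines to nitroarenes by perborate in warm acetic acid is a standard functional-group oxidation (through the hydroxylamine and nitroso stages), and adding 1 slowly into excess oxidant keeps free amine scarce so that azo and azoxy condensation is held back while the diaryl ether stays inert.

Step 2
Reactants: 2 1,1'-oxybis(3-nitrobenzene)
Product: 3 N,N'-[oxybis(3,1-phenylene)]bis(hydroxylamine)
Conditions: 5% Rh/C (cat.), N2H4·H2O (2.2 equiv), THF, 0 °C to rt, Ar
Reagents that add atoms: none
Why: Catalytic transfer hydrogenation of nitroarenes with hydrazine over Rh/C is known to halt at the N-arylhydroxylamine when run cold with about one hydrazine per nitro group, so both nitro groups should be reduced without N–O cleavage.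

Step 3
Reactants: 3 N,N'-[oxybis(3,1-phenylene)]bis(hydroxylamine); 4 methanol
Product: 6 3,3'-oxybis(4-methoxyaniline), via monorearranged hydroxylamine 5 (not isolated)
Conditions: conc. H2SO4 (10 equiv), dry degassed MeOH (0.02 M in 3), reflux, Ar; then aq. NaHCO3
Reagents that add atoms: methanol (compound 4), CO
Why: In strong acid each NHOH group is O-protonated and loses water to give an N-aryl nitrenium ion (an iminocyclohexadienyl cation) whose positive charge rests on the carbons ortho and para to nitrogen. Methanol, present as solvent, adds at the para carbon, which is C2 and therefore the carbon next to the ether-bearing C1, and loss of the C2 proton rearomatises that ring to a 4-methoxyaniline; the second ring follows by way of 5. The closest known reaction type is the Bamberger rearrangement of N-arylhydroxylamines in acidic alcohols to 4-alkoxyanilines, which also takes 3-substituted substrates to the para product. No ring is closed and no stereocentre is created. The step needs para over ortho capture and solvolysis over bimolecular azoxy formation or disproportionation: the first rests on the innate para preference of the nitrenium ion, which the aryloxy group (meta to nitrogen and cross-conjugated with the cation) should not override, and the second on high dilution, exclusion of oxygen and protonation of the product amines. Dry methanol in large excess should make methanol rather than water the nucleophile.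

Step 4
Reactants: 6 3,3'-oxybis(4-methoxyaniline)
Product: 7 3,3'-oxybis(2,6-dibromo-4-methoxyaniline)
Conditions: NBS (4.05 equiv), MeCN, 0 °C to rt, dark
Reagents that add atoms: N-bromosuccinimide, O=C1CCC(=O)N1Br
Why: In this electrophilic aromatic bromination the free NH2 is the strongest donor of each ring and its para position is blocked by OMe, so two bromines per ring should enter ortho to nitrogen (C4 and C6), as in the known 2,6-dibromination of 4-methoxyaniline, and the exact stoichiometry spares the position ortho to OMe.

Step 5
Reactants: 7 3,3'-oxybis(2,6-dibromo-4-methoxyaniline)
Product: 9 1,1'-oxybis(2,4-dibromo-6-methoxybenzene), via bis(diazonium) salt 8 (not isolated)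
Conditions: NaNO2, conc. H2SO4, AcOH, 0–5 °C; then 50% aq. H3PO2, 0 °C to rt
Reagents that add atoms: none
Why: Diazotisation of weakly basic 2,6-dibromoanilines with nitrosylsulfuric acid followed by hypophosphorous acid reduction (Kornblum hydrodediazoniation, a radical chain) is the classical removal of an amino group used as a temporary director, and the chloride-free medium avoids halide exchange ortho to the diazonium groups.

Step 6
Reactants: 9 1,1'-oxybis(2,4-dibromo-6-methoxybenzene)
Product: 11 3,5-dibromo-2-(2,4-dibromo-6-methoxyphenoxy)phenol, via aryloxydibromoborane 10 (not isolated)
Conditions: BBr3 (1.0 equiv), CH2Cl2, −78 to 0 °C, stopped at partial conversion; then H2O; recovered 9 resubmitted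
Reagents that add atoms: none
Why: BBr3 cleavage of an aryl methyl ether (O-complexation, bromide attack at methyl, hydrolysis of the aryloxyborane) acts on two equivalent methoxy groups, so limiting reagent at low temperature should favour the mono-phenol, which is separated by chromatography from unreacted diether and from any bisphenol.

**Compound list**

1 | 3,3'-oxydianiline | Nc1cccc(Oc2cccc(N)c2)c1 | starting material
2 | 1,1'-oxybis(3-nitrobenzene) | O=[N+]([O-])c1cccc(Oc2cccc([N+](=O)[O-])c2)c1 | intermediate
3 | N,N'-[oxybis(3,1-phenylene)]bis(hydroxylamine) | ONc1cccc(Oc2cccc(NO)c2)c1 | intermediate
4 | methanol | CO | starting material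
5 | N-[3-(5-amino-2-methoxyphenoxy)phenyl]hydroxylamine (not isolated) | COc1ccc(N)cc1Oc1cccc(NO)c1 | intermediate
6 | 3,3'-oxybis(4-methoxyaniline) | COc1ccc(N)cc1Oc1cc(N)ccc1OC | intermediate
7 | 3,3'-oxybis(2,6-dibromo-4-methoxyaniline) | COc1cc(Br)c(N)c(Br)c1Oc1c(Br)c(N)c(Br)cc1OC | intermediate
8 | 3,3'-oxybis(2,6-dibromo-4-methoxybenzenediazonium) bis(hydrogen sulfate) (not isolated) | COc1cc(Br)c([N+]#N)c(Br)c1Oc1c(Br)c([N+]#N)c(Br)cc1OC.OS(=O)(=O)[O-].OS(=O)(=O)[O-] | intermediate
9 | 1,1'-oxybis(2,4-dibromo-6-methoxybenzene) | COc1cc(Br)cc(Br)c1Oc1c(Br)cc(Br)cc1OC | intermediate
10 | dibromo[3,5-dibromo-2-(2,4-dibromo-6-methoxyphenoxy)phenoxy]borane (not isolated) | COc1cc(Br)cc(Br)c1Oc1c(OB(Br)Br)cc(Br)cc1Br | intermediate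
11 | 3,5-dibromo-2-(2,4-dibromo-6-methoxyphenoxy)phenol | COc1cc(Br)cc(Br)c1Oc1c(O)cc(Br)cc1Br | target

**Step count**

Total: 6 steps. Longest linear sequence: 6 steps (1 to 11), with methanol 4 entering in step 3.

**Steps most likely to fail, with fallbacks**

Step 3. The nitrenium ions may be captured at an ortho carbon, may condense with a second molecule (azoxy formation, disproportionation to amine and nitroso compound), or the second ring may rearrange less cleanly than the first, so that the twofold para-methoxylation gives a mixture. The fallback sets out from dinitro ether 2 and forms the same two C2–O bonds at the nitro oxidation level with a nucleophilic oxygen. Vicarious nucleophilic substitution of hydrogen with tert-butyl hydroperoxide and t-BuOK in liquid NH3/THF at −33 °C should hydroxylate para to each nitro group and give 2,2'-oxybis(4-nitrophenol) F1. O-Methylation with MeI and K2CO3 in DMF should give 2,2'-oxybis(1-methoxy-4-nitrobenzene) F2. Hydrogenation over Pd/C in EtOAc–MeOH reduces both nitro groups and comes back to the route at 6.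

Step 6. The second ether cleavage may compete with the first, since one boron can cleave more than one ether and the aryloxyborane 10 sits next to the remaining methoxy group. Over-cleavage to the bisphenol and low conversion per pass would then erode the yield. The fallback sets out from 9 and builds up instead of cutting down. Excess BBr3 in CH2Cl2 at 0 °C to rt should remove both methyl groups to give 2,2'-oxybis(3,5-dibromophenol) F3. One equivalent each of K2CO3 and MeI in acetone should then alkylate once: the hydrogen-bonded monophenoxide should be the dominant anion and the neutral monoether is less acidic than the bisphenol. This arrives at 11.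

Step 2. Reduction may run on to the amine in one or both rings, or the isolated bis-hydroxylamine may condense or air-oxidise to azoxy material during work-up. The fallback sets out from 2 and avoids isolating 3. Hydrogenation over Pt/C (H2, a little DMSO as modifier) directly in methanolic H2SO4 at about 50 °C forms each hydroxylamine in the acidic medium, where it should rearrange before it is reduced further. This is the one-pot nitroarene to 4-alkoxyaniline variant of the Bamberger process; 3 and 5 are then only transient and the sequence comes back at 6. No compound outside the list is made (F0).

**Further compounds**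

F1 | step 3 | 2,2'-oxybis(4-nitrophenol) | Oc1ccc(cc1Oc1cc(ccc1O)[N+](=O)[O-])[N+](=O)[O-]
F2 | step 3 | 2,2'-oxybis(1-methoxy-4-nitrobenzene) | COc1ccc(cc1Oc1cc(ccc1OC)[N+](=O)[O-])[N+](=O)[O-]
F3 | step 6 | 2,2'-oxybis(3,5-dibromophenol) | Oc1cc(Br)cc(Br)c1Oc1c(O)cc(Br)cc1Br
F0 | step 2 | none | none
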